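# Proposed synthesis of methyl 2-[2-(hydroxymethyl)-4,6-dimethoxyphenoxy]-4-methyl-6-[(3-methylbut-2-en-1-yl)oxy]benzoate (CNP0573678.0)

Numbering used throughout: ring A is the benzoate ring (C1 ester, C2 prenyl ether, C4 methyl, C6 ether carbon). Ring B is the phenoxy ring (C1' ether carbon, C2' hydroxymethyl, C4' and C6' methoxy).

## The problem

The target is a diaryl ether of two electron-rich, fully differentiated benzene rings. The ether bond is the hard part: the ring B oxygen on C1' is flanked by substituents at C2' and C6', and the ring A carbon C6 sits next to the C1 ester. Neither ring is electron-poor enough for a plain intermolecular displacement. There is no stereocentre, and the prenyl alkene ends in two identical methyl groups, so the task is one of regiochemistry and chemoselectivity only. The two ring A oxygens (C2 and C6) are equivalent in any symmetric precursor and must be told apart once, one as the prenyl ether and one as the aryl ether. The prenyl aryl ether will not tolerate strong acid, hydrogenation, hydroboration or prolonged strong heating. The doubly ortho-flanked methyl ester must survive whatever sets the C2' carbon to the alcohol oxidation level. The feature that opens the route is the pairing of two facts. Ring A C6 is ortho to the C1 ester, which can take up the negative charge of an ipso attack. Ring B C2' carries a one-carbon group that, as a carboxylic acid, can first be tied to the C6 oxygen as an aryl ester, so that the ring B oxygen reaches C6 through a six-membered transition state.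

## Retrosynthesis

**Target 14 to acid 12.** The C2' hydroxymethyl group is taken back to a carboxylic acid. No skeletal bond is cut. The acid and the methyl ester belong to different functional classes, so the forward step only has to activate the acid (as mixed anhydride 13) and reduce it with NaBH4, which leaves the hindered ester and the alkene alone. Borane is avoided because of the alkene. Carrying an aldehyde instead would lose the tether needed one step earlier.

**Acid 12 to depside 10.** The ether bond between the ring B oxygen and ring A C6 is cut, and the ring B carboxyl is reconnected to the C6 oxygen as an aryl ester. The alternative is a direct copper-mediated coupling of phenol 3 with an ortho-formyl aryl bromide. That would ask a chelated, ester-flanked phenol to attack a doubly ortho-substituted, electron-rich aryl halide. The rearrangement replaces that hindered bimolecular event with an intramolecular O-to-O aryl migration through the spiro adduct 11. The precursor is simpler by construction: an ester between a phenol and a salicylic acid. The forward step needs a free ring B phenol, dry base in a dipolar aprotic solvent, and ipso attack faster than ester cleavage.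

**Depside 10 to silyl ether 9, then to acid 7 and phenol 3.** The acyl–oxygen bond of the depside is cut, giving the ring A phenol 3 and a salicylic acid. The acid's own phenol must be masked during acylation, or it would self-condense. A tert-butyldimethylsilyl ether is chosen because buffered fluoride removes it without touching the aryl ester, the methyl ester or the prenyl ether. A benzyl ether would need hydrogenolysis, which the alkene does not allow, and an acetal would need acid, which the prenyl ether does not allow. The forward step must acylate a hydrogen-bonded phenol, so the acid is used as its chloride 8, made under neutral conditions.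

**Phenol 3 to diol 1 and bromide 2.** The prenyl O–CH2 bond is cut. The symmetric diol 1 needs only one alkylation. After the first ether forms, the remaining hydroxyl is locked in a hydrogen bond to the ester carbonyl and is much less reactive, which is what gives mono-selectivity. Putting the prenyl group on before the rearrangement matters: a free ring A phenoxide would deactivate C6 towards ipso attack.

**Acid 7 to aldehyde 6, phenol 5 and 2,4-dimethoxyphenol 4.** The acid goes back to the aldehyde (chlorite oxidation), the silyl ether to the free salicylaldehyde 5, and the formyl C–C bond is cut to give 4. Its only free ortho position is the one required, so a magnesium-directed ortho-formylation sets the substitution pattern without isomers. Ordinary electrophilic formylation would favour the positions activated by the methoxy groups.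

## Roads not taken

**Alternative 1: ring A by Diels–Alder aromatisation.** The cut is through ring A bonds C1–C2 and C5–C6. The dienophile is the aryloxypropiolate A1 (methyl 3-aryloxyprop-2-ynoate carrying the finished, silyl-protected ring B). The diene is the vinylketene silyl acetal A2 (1-methoxy-3-methyl-1-(trimethylsilyloxy)buta-1,3-diene). Cycloaddition followed by collapse of the silyl methyl ketal would give the 6-aryloxysalicylate A3, which needs only prenylation and desilylation.
- Merits: the aryl–oxygen bond is made to an sp carbon, the least hindered setting possible. Polarisation of both partners fixes the ring A pattern. The prenyl ether goes on last and sees no acylation or heating, which is better than the chosen plan, where it is carried through five steps.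
- Weak points: A1 is a push–pull alkyne whose β-carbon is deactivated by the aryloxy donor, so forcing conditions would be needed, under which A2 is prone to silyl transfer and decomposition. Aromatisation must expel the right group from the ketal, or a methyl ether ends up where the prenyl ether belongs. Making A1 from a doubly ortho-substituted phenol takes several strongly basic steps.
- Comparison: the step count is similar. The chosen plan offers a key step with close precedent on depsides and mild reagents throughout.

**Alternative 2: ring B folded from a triketo ester.** The cut is the ring B bond C1'–C2'. The precursor is the 7-aryloxy-2,4,6-trioxoheptanoate A4. Base would enolise the aryloxymethylene terminus, which would add to the keto ester carbonyl; dehydration and enolisation would give the 2-aryloxy-3,5-dihydroxybenzoate A5.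
- Merits: the ether bond is made as a simple alkylation of phenol 3 on an sp3 carbon, so the hindered aryl ether problem disappears, and the ring B oxygenation pattern follows from the chain. On ease of forming the ether bond this road is as good as or better than the chosen one.
- Weak points: the carbon that must act as nucleophile is the least acidic methylene of A4, and such chains readily close to pyranones instead. Building a poly-β-carbonyl chain by polyanion chemistry next to the ring A ester is delicate. After A5, two O-methylations are needed, then reduction of one methyl ester beside another, distinguished only by hindrance.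
- Comparison: the chosen plan distinguishes an acid from an ester at the final step, a difference of functional class, and is shorter.

**Alternative 3: ring B by Danheiser benzannulation.** The cut breaks ring B into the racemic 4-aryloxycyclobutenone A6 and methoxyacetylene A7. Heating would open A6 to a vinylketene, which would add A7 in a [2+2] sense; 4π opening to a dienylketene and 6π-electrocyclisation would give the phenol A8.
- Merits: one operation builds the pentasubstituted ring B with defined regiochemistry. The ether oxygen is attached at an sp3 carbon beforehand. The benzylic carbon is at the alcohol level from the start, so no late chemoselective reduction is needed, which is a real advantage over the chosen plan.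
- Weak points: A6 needs a multistep preparation of its own. A7 is volatile and unstable. The phenol of A8, flanked by the aryloxy group, still needs methylation, then desilylation. The thermal step is run with the prenyl aryl ether present.
- Comparison: the route is clearly longer. The chosen plan accepts one extra redox step and uses catalogue materials and standard reactions up to the key step.

Key step: step 7

## Route

Step 1
Reactants: 1 methyl 2,6-dihydroxy-4-methylbenzoate; 2 prenyl bromide (1-bromo-3-methylbut-2-ene)
Product: 3 methyl 2-hydroxy-4-methyl-6-[(3-methylbut-2-en-1-yl)oxy]benzoate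
Conditions: K2CO3 (1.1 equiv), 2 (1.0 equiv), acetone, rt to 40 °C
Reagents that add atoms: none
Why: Williamson ether synthesis; after the first O-alkylation the remaining hydroxyl is chelated to the ester carbonyl and much less acidic and nucleophilic, so the mono-ether should dominate, and K2CO3 in acetone favours O- over C-alkylation.

Step 2
Reactants: 4 2,4-dimethoxyphenol
Product: 5 2-hydroxy-3,5-dimethoxybenzaldehyde
Conditions: MgCl2, Et3N, paraformaldehyde, MeCN, reflux; dilute HCl work-up
Reagents that add atoms: paraformaldehyde (as formaldehyde), C=O
Why: Magnesium-mediated ortho-formylation (Casnati–Skattebøl); the magnesium phenoxide delivers formaldehyde to the only free ortho position and a second equivalent of formaldehyde oxidises the benzylic alkoxide to the aldehyde, so no regioisomer can form.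

Step 3
Reactants: 5 2-hydroxy-3,5-dimethoxybenzaldehyde
Product: 6 2-[(tert-butyldimethylsilyl)oxy]-3,5-dimethoxybenzaldehyde
Conditions: TBSCl, imidazole, DMF, rt
Reagents that add atoms: tert-butyldimethylsilyl chloride (TBSCl), CC(C)(C)[Si](C)(C)Cl
Why: Standard silylation of a phenol with TBSCl and imidazole; DMF gives enough reactivity for a phenol flanked by methoxy and formyl groups, as for other 3-alkoxysalicylaldehydes.

Step 4
Reactants: 6 2-[(tert-butyldimethylsilyl)oxy]-3,5-dimethoxybenzaldehyde
Product: 7 2-[(tert-butyldimethylsilyl)oxy]-3,5-dimethoxybenzoic acid
Conditions: NaClO2, NaH2PO4, 2-methyl-2-butene (excess), t-BuOH/H2O, 0 °C to rt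
Reagents that add atoms: sodium chlorite (NaClO2), [Na+].[O-]Cl=O
Why: Pinnick oxidation; the buffered chlorite oxidises the aldehyde without disturbing the aryl silyl ether, and the alkene scavenger removes hypochlorous acid before it can chlorinate the electron-rich ring.

Step 5
Reactants: 7 2-[(tert-butyldimethylsilyl)oxy]-3,5-dimethoxybenzoic acid; 3 methyl 2-hydroxy-4-methyl-6-[(3-methylbut-2-en-1-yl)oxy]benzoate
Product: 9 2-(methoxycarbonyl)-5-methyl-3-[(3-methylbut-2-en-1-yl)oxy]phenyl 2-[(tert-butyldimethylsilyl)oxy]-3,5-dimethoxybenzoate, via acid chloride 8 (not isolated)
Conditions: 1-chloro-N,N,2-trimethylprop-1-en-1-amine, CH2Cl2, 0 °C to rt; then 3, Et3N, DMAP (cat.), CH2Cl2, 0 °C to rt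
Reagents that add atoms: none
Why: Acid chloride formation with the Ghosez reagent is neutral and spares the silyl ether; DMAP-catalysed acylation of the phenol is the usual way to esterify a hydrogen-bonded salicylate-type hydroxyl, and the prenyl ether is inert to it.

Step 6
Reactants: 9 2-(methoxycarbonyl)-5-methyl-3-[(3-methylbut-2-en-1-yl)oxy]phenyl 2-[(tert-butyldimethylsilyl)oxy]-3,5-dimethoxybenzoate
Product: 10 2-(methoxycarbonyl)-5-methyl-3-[(3-methylbut-2-en-1-yl)oxy]phenyl 2-hydroxy-3,5-dimethoxybenzoate
Conditions: TBAF, AcOH (1:1), THF, 0 °C
Reagents that add atoms: none
Why: Fluoride cleavage of an aryl silyl ether is fast at 0 °C; acetic acid protonates the phenoxide as it forms, so the aryl ester is neither cleaved nor rearranged early and the chelated phenol 10 can be isolated.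

Step 7
Reactants: 10 2-(methoxycarbonyl)-5-methyl-3-[(3-methylbut-2-en-1-yl)oxy]phenyl 2-hydroxy-3,5-dimethoxybenzoate
Product: 12 2-{2-(methoxycarbonyl)-5-methyl-3-[(3-methylbut-2-en-1-yl)oxy]phenoxy}-3,5-dimethoxybenzoic acid, via spiro Meisenheimer adduct 11 (not isolated)
Conditions: K2CO3 (anhydrous, 2–3 equiv), dry DMSO, 60 °C, Ar; then cold aq. HCl to pH 3
Reagents that add atoms: none
Why: K2CO3 deprotonates the ring B phenol of 10, and in DMSO the poorly solvated phenoxide adds to ring A C6, ipso to the acyloxy group and ortho to the C1 ester, giving the spiro adduct 11 with its charge held as the ester enolate; cleavage of the acyl O–C6 bond then releases the carboxylate and leaves the ring B oxygen on C6. The closest known reaction type is the Smiles rearrangement of depsides to diaryl ether carboxylic acids under K2CO3 in DMSO, as used to prepare depsidones. No ring of the product is closed: the transient 1,3-benzodioxin-4-one ring of 11 forms by 6-exo-trig attack and opens again in the same step, and no stereocentre is created. The step needs ipso attack to outrun acyl transfer and ester cleavage; C6 is the only electrophilic carbon the phenoxide can reach through a six-membered transition state (attack on the ring A methyl ester would need an eight-membered one), and dry conditions keep hydroxide away from the activated aryl ester. Forming the spiro centre lifts C6 out of the ring plane, which lets the doubly ortho-flanked ester turn into conjugation with the developing anion. The prenyloxy and methyl groups are meta to C6 and do not donate to the carbons that carry the charge. Exchange of a phenoxide for a far less basic carboxylate makes the migration irreversible, and acidification on work-up gives 12.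

Step 8
Reactants: 12 2-{2-(methoxycarbonyl)-5-methyl-3-[(3-methylbut-2-en-1-yl)oxy]phenoxy}-3,5-dimethoxybenzoic acid
Product: 14 methyl 2-[2-(hydroxymethyl)-4,6-dimethoxyphenoxy]-4-methyl-6-[(3-methylbut-2-en-1-yl)oxy]benzoate, via isobutyl mixed carbonic anhydride 13 (not isolated)
Conditions: i-BuOCOCl, N-methylmorpholine, THF, −15 °C; then NaBH4, H2O, −15 to 0 °C
Reagents that add atoms: none
Why: Mixed-anhydride activation followed by NaBH4 reduction; only the activated acyl group is electrophilic enough for borohydride at low temperature, so the hindered methyl ester and the trisubstituted alkene should be untouched.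

## Compound list

1 | methyl 2,6-dihydroxy-4-methylbenzoate | COC(=O)c1c(O)cc(C)cc1O | starting material
2 | prenyl bromide (1-bromo-3-methylbut-2-ene) | CC(C)=CCBr | starting material
3 | methyl 2-hydroxy-4-methyl-6-[(3-methylbut-2-en-1-yl)oxy]benzoate | COC(=O)c1c(O)cc(C)cc1OCC=C(C)C | intermediate
4 | 2,4-dimethoxyphenol | COc1ccc(O)c(OC)c1 | starting material
5 | 2-hydroxy-3,5-dimethoxybenzaldehyde | COc1cc(C=O)c(O)c(OC)c1 | intermediate
6 | 2-[(tert-butyldimethylsilyl)oxy]-3,5-dimethoxybenzaldehyde | COc1cc(C=O)c(O[Si](C)(C)C(C)(C)C)c(OC)c1 | intermediate
7 | 2-[(tert-butyldimethylsilyl)oxy]-3,5-dimethoxybenzoic acid | COc1cc(C(=O)O)c(O[Si](C)(C)C(C)(C)C)c(OC)c1 | intermediate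
8 | 2-[(tert-butyldimethylsilyl)oxy]-3,5-dimethoxybenzoyl chloride | COc1cc(C(Cl)=O)c(O[Si](C)(C)C(C)(C)C)c(OC)c1 | intermediate
9 | 2-(methoxycarbonyl)-5-methyl-3-[(3-methylbut-2-en-1-yl)oxy]phenyl 2-[(tert-butyldimethylsilyl)oxy]-3,5-dimethoxybenzoate | COC(=O)c1c(OCC=C(C)C)cc(C)cc1OC(=O)c1cc(OC)cc(OC)c1O[Si](C)(C)C(C)(C)C | intermediate
10 | 2-(methoxycarbonyl)-5-methyl-3-[(3-methylbut-2-en-1-yl)oxy]phenyl 2-hydroxy-3,5-dimethoxybenzoate | COC(=O)c1c(OCC=C(C)C)cc(C)cc1OC(=O)c1cc(OC)cc(OC)c1O | intermediate
11 | potassium salt of the spiro Meisenheimer adduct (ring A C6 as spiro carbon of a 1,3-benzodioxin-4-one, charge as the C1 ester enolate) | COC([O-])=C1C(OCC=C(C)C)=CC(C)=CC12OC(=O)c3cc(OC)cc(OC)c3O2.[K+] | intermediate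
12 | 2-{2-(methoxycarbonyl)-5-methyl-3-[(3-methylbut-2-en-1-yl)oxy]phenoxy}-3,5-dimethoxybenzoic acid | COC(=O)c1c(OCC=C(C)C)cc(C)cc1Oc1c(C(=O)O)cc(OC)cc1OC | intermediate
13 | isobutyl carbonic anhydride of acid 12 | COC(=O)c1c(OCC=C(C)C)cc(C)cc1Oc1c(C(=O)OC(=O)OCC(C)C)cc(OC)cc1OC | intermediate
14 | methyl 2-[2-(hydroxymethyl)-4,6-dimethoxyphenoxy]-4-methyl-6-[(3-methylbut-2-en-1-yl)oxy]benzoate | COC(=O)c1c(OCC=C(C)C)cc(C)cc1Oc1c(CO)cc(OC)cc1OC | target

## Step count and risk

Total step count: 8. Longest linear sequence: 7 steps (4 to 14 through steps 2 to 8); the ring A branch (step 1) joins at step 5.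

**Step 7 (key step).** The ipso attack may be slow: ring A is activated by a single ester that is twisted out of conjugation in the ground state. Cleavage of the aryl ester by traces of water, or fragmentation of the depside back to the ring A phenoxide, could then overtake the migration. The fallback leaves the rearrangement and makes the ether bond by copper catalysis. Setting out from phenol 3, Ullmann coupling with 2-bromo-3,5-dimethoxybenzaldehyde F1 (CuI, N,N-dimethylglycine, Cs2CO3, dioxane, 100 °C), in which the ortho formyl group assists oxidative addition, would give methyl 2-(2-formyl-4,6-dimethoxyphenoxy)-4-methyl-6-[(3-methylbut-2-en-1-yl)oxy]benzoate F2. NaBH4 in MeOH at 0 °C would reduce the aldehyde and rejoin the route at target 14. This is shorter, but it relies on a hindered bimolecular coupling, which is why it is held in reserve.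

**Step 8.** Hydride may attack the carbonate carbonyl of 13 instead of the aroyl carbonyl, which is shielded by the ortho aryloxy group; this would return acid 12. The anhydride could also disproportionate before reduction. The fallback sets out from 12 and uses an activated form with a single electrophilic carbonyl. Carbonyldiimidazole in THF would give the acyl imidazole methyl 2-[2-(imidazol-1-ylcarbonyl)-4,6-dimethoxyphenoxy]-4-methyl-6-[(3-methylbut-2-en-1-yl)oxy]benzoate F4, and NaBH4 in THF/H2O at 0 °C would reduce it to target 14.

**Step 5.** Acylation of the chelated, ester-flanked phenol 3 may be slow enough for acid chloride 8 to decay by silyl transfer and self-condensation. The fallback reverses the order of the two ring A functionalisations. Setting out from diol 1, whose first hydroxyl is less tightly chelated, acylation with one equivalent of 8 (Et3N, DMAP, CH2Cl2) would give methyl 2-({2-[(tert-butyldimethylsilyl)oxy]-3,5-dimethoxybenzoyl}oxy)-6-hydroxy-4-methylbenzoate F3. Alkylation of the remaining hydroxyl with prenyl bromide 2 (K2CO3, acetone) would then rejoin the route at 9. Acyl migration between the two ring A oxygens of F3 is degenerate and does no harm.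

**Step 1.** Over-alkylation to the bis-ether, or C-prenylation of the electron-rich ring through the phenoxide, would lower the supply of 3. The fallback sets out from 1 and uses a Mitsunobu etherification with 3-methylbut-2-en-1-ol (PPh3, diisopropyl azodicarboxylate, THF, 0 °C). No free phenoxide is present and the chelated second hydroxyl does not react, so the route is rejoined at 3. This fallback makes no new compound (F0).

## Further compounds

F1 | step 7 | 2-bromo-3,5-dimethoxybenzaldehyde | COc1cc(C=O)c(Br)c(OC)c1
F2 | step 7 | methyl 2-(2-formyl-4,6-dimethoxyphenoxy)-4-methyl-6-[(3-methylbut-2-en-1-yl)oxy]benzoate | COC(=O)c1c(OCC=C(C)C)cc(C)cc1Oc1c(C=O)cc(OC)cc1OC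
F4 | step 8 | methyl 2-[2-(imidazol-1-ylcarbonyl)-4,6-dimethoxyphenoxy]-4-methyl-6-[(3-methylbut-2-en-1-yl)oxy]benzoate | COC(=O)c1c(OCC=C(C)C)cc(C)cc1Oc1c(C(=O)n2ccnc2)cc(OC)cc1OC
F3 | step 5 | methyl 2-({2-[(tert-butyldimethylsilyl)oxy]-3,5-dimethoxybenzoyl}oxy)-6-hydroxy-4-methylbenzoate | COC(=O)c1c(O)cc(C)cc1OC(=O)c1cc(OC)cc(OC)c1O[Si](C)(C)C(C)(C)C
F0 | step 1 | none | none
A1 | alternative 1 | methyl 3-[2-({[tert-butyl(dimethyl)silyl]oxy}methyl)-4,6-dimethoxyphenoxy]prop-2-ynoate | COC(=O)C#COc1c(CO[Si](C)(C)C(C)(C)C)cc(OC)cc1OC
A2 | alternative 1 | 1-methoxy-3-methyl-1-(trimethylsilyloxy)buta-1,3-diene | COC(O[Si](C)(C)C)=CC(C)=C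
A3 | alternative 1 | methyl 2-[2-({[tert-butyl(dimethyl)silyl]oxy}methyl)-4,6-dimethoxyphenoxy]-6-hydroxy-4-methylbenzoate | COC(=O)c1c(O)cc(C)cc1Oc1c(CO[Si](C)(C)C(C)(C)C)cc(OC)cc1OC
A4 | alternative 2 | methyl 7-{2-(methoxycarbonyl)-5-methyl-3-[(3-methylbut-2-en-1-yl)oxy]phenoxy}-2,4,6-trioxoheptanoate | COC(=O)C(=O)CC(=O)CC(=O)COc1cc(C)cc(OCC=C(C)C)c1C(=O)OC
A5 | alternative 2 | methyl 2-{2-(methoxycarbonyl)-5-methyl-3-[(3-methylbut-2-en-1-yl)oxy]phenoxy}-3,5-dihydroxybenzoate | COC(=O)c1cc(O)cc(O)c1Oc1cc(C)cc(OCC=C(C)C)c1C(=O)OC
A6 | alternative 3 | methyl 2-{[2-({[tert-butyl(dimethyl)silyl]oxy}methyl)-4-oxocyclobut-2-en-1-yl]oxy}-4-methyl-6-[(3-methylbut-2-en-1-yl)oxy]benzoate (racemic) | O=C1C=C(CO[Si](C)(C)C(C)(C)C)C1Oc1cc(C)cc(OCC=C(C)C)c1C(=O)OC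
A7 | alternative 3 | methoxyacetylene (methoxyethyne) | COC#C
A8 | alternative 3 | methyl 2-[2-hydroxy-4-methoxy-6-({[tert-butyl(dimethyl)silyl]oxy}methyl)phenoxy]-4-methyl-6-[(3-methylbut-2-en-1-yl)oxy]benzoate | COc1cc(CO[Si](C)(C)C(C)(C)C)c(Oc2cc(C)cc(OCC=C(C)C)c2C(=O)OC)c(O)c1
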